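**Retrosynthetic overview**
- The C8 ester is cut last: N-methylurocanic acid (Knoevenagel–Doebner from an imidazole aldehyde and malonic acid) is coupled to the C8 alcohol.
- The 4,7-oxa-bridged dihydrofuran hemiketal comes from a pyranose → furanose ring contraction, after C7 methylation of the pyranone made by Achmatowicz ring expansion of a [6](2,5)furanophane carbinol.
- The furanophane is closed at C3–C4 (furan C–H borylation, then intramolecular Suzuki–Miyaura coupling) from a (Z)-α-bromoacrylate; C2=C3 comes from the C2 aldehyde and methyl tribromoacetate, C8 from asymmetric transfer hydrogenation of a 2-acylfuran.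
- Ring A comes from a catalytic asymmetric [4+2] of (E)-4-methylpent-2-enal with a 1-furyl-1-siloxy triene, itself made from 2-acetylfuran and tiglic aldehyde.
- Ring order: cyclohexene ring A → ten-membered furanophane → pyranone (expansion) → dihydrofuran (contraction).

Assumption: sarcodictyin numbering is used for all intermediates (ring A = C1, C14 (iPr), C13, C12=C11 (Me), C10; ten-membered ring = C1–C10; CO2Me on C3; oxygen bridge C4–O–C7), and the target read from the SMILES is (1S,4R,7S,8S,10R,14R).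

Step 1
Reactants: 1 2-acetylfuran; 2 (E)-2-methylbut-2-enal (tiglic aldehyde)
Product: 4 (2E,4E)-1-(furan-2-yl)-4-methylhexa-2,4-dien-1-one, via aldol adduct 3 (not isolated)
Conditions: NaOH (10% aq), EtOH, 0 → 25 °C
Reagents that add atoms: none
Why: Claisen–Schmidt (crossed aldol) condensation: the methyl ketone is the only partner with an α-hydrogen, and E1cB dehydration gives the (E)-enone, so C8–C13 and the C11 methyl are assembled in one operation.

Step 2
Reactants: 4 (2E,4E)-1-(furan-2-yl)-4-methylhexa-2,4-dien-1-one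
Product: 5 tert-butyl{[(1Z,3E)-1-(furan-2-yl)-4-methylhexa-1,3,5-trien-1-yl]oxy}dimethylsilane
Conditions: TBSOTf, Et3N, CH2Cl2, 0 °C
Reagents that add atoms: tert-butyldimethylsilyl trifluoromethanesulfonate, CC(C)(C)[Si](C)(C)OS(=O)(=O)C(F)(F)F
Why: Soft enolisation: O-silylation gives a pentadienyl-type oxocarbenium ion whose only acidified hydrogens are on the terminal (ε) methyl, so deprotonation gives the linear silyl trienol ether, with the 3E geometry following from the s-trans conformer of the dienone.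

Step 3
Reactants: 5 tert-butyl{[(1Z,3E)-1-(furan-2-yl)-4-methylhexa-1,3,5-trien-1-yl]oxy}dimethylsilane; 6 (E)-4-methylpent-2-enal
Product: 8 (1R,2R,6R)-2-[2-(furan-2-yl)-2-oxoethyl]-3-methyl-6-(propan-2-yl)cyclohex-3-ene-1-carbaldehyde, via silyl enol ether cycloadduct 7 (not isolated)
Conditions: (2S,5S)-5-benzyl-2-tert-butyl-3-methylimidazolidin-4-one (20 mol %), 2,4-dinitrobenzoic acid (20 mol %), CH2Cl2, H2O (2 equiv), −40 °C; then 1 M HCl, THF, 0 °C
Reagents that add atoms: none
Why: Proposed new method: the imidazolidinone converts 6 into an (E)-iminium ion (LUMO lowering), and the terminal s-cis diene C10=C11–C12=C13 of triene 5, whose HOMO is raised by the remote siloxy donor and is largest at C13, adds endo to the face not shielded by the benzyl group, so C13 bonds to the β-carbon (C14, R) and C10 to the α-carbon, giving iPr/CHO trans (E-dienophile) and CHO/C9 cis (E-diene, endo) while the hindered inner diene stays untouched, and acidic work-up unmasks the C8 ketone; the closest known reaction types are the imidazolidinone-catalysed Diels–Alder reaction of enals with simple acyclic dienes and the iminium-catalysed Mukaiyama–Michael addition of silyl enol ethers to β-branched enals, but a 1-aryl-1-siloxy triene has not been used as the diene.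

Step 4
Reactants: 8 (1R,2R,6R)-2-[2-(furan-2-yl)-2-oxoethyl]-3-methyl-6-(propan-2-yl)cyclohex-3-ene-1-carbaldehyde; 9 methyl tribromoacetate
Product: 11 methyl (2Z)-2-bromo-3-[(1R,2R,6R)-2-[2-(furan-2-yl)-2-oxoethyl]-3-methyl-6-(propan-2-yl)cyclohex-3-en-1-yl]prop-2-enoate, via dibromo aldolate 10 (not isolated)
Conditions: CrCl2 (6 equiv), THF, 25 °C
Reagents that add atoms: none
Why: Chromium-Reformatsky addition followed by reductive elimination (Z-selective α-haloacrylate olefination): divalent chromium turns the tribromoacetate into a dibromo enolate that adds only to the aldehyde (the aryl ketone is inert), and a second reduction triggers elimination to the (Z)-α-bromoacrylate, which puts bromine cis to C1 as the ring closure needs.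

Step 5
Reactants: 11 methyl (2Z)-2-bromo-3-[(1R,2R,6R)-2-[2-(furan-2-yl)-2-oxoethyl]-3-methyl-6-(propan-2-yl)cyclohex-3-en-1-yl]prop-2-enoate
Product: 12 methyl (2Z)-2-bromo-3-[(1R,2R,6R)-2-[(2S)-2-(furan-2-yl)-2-hydroxyethyl]-3-methyl-6-(propan-2-yl)cyclohex-3-en-1-yl]prop-2-enoate
Conditions: RuCl(p-cymene)[(S,S)-TsDPEN] (2 mol %), HCO2H/Et3N 5:2, CH2Cl2, 25 °C
Reagents that add atoms: none
Why: Noyori–Ikariya asymmetric transfer hydrogenation: 2-acylfurans are privileged substrates, and the (S,S)-catalyst delivers hydride in the same sense as for acetophenone to give the (8S)-carbinol under reagent control, leaving the ester and vinyl bromide untouched.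

Step 6
Reactants: 12 methyl (2Z)-2-bromo-3-[(1R,2R,6R)-2-[(2S)-2-(furan-2-yl)-2-hydroxyethyl]-3-methyl-6-(propan-2-yl)cyclohex-3-en-1-yl]prop-2-enoate
Product: 14 furanophane alcohol (1S,8S,10R,14R; ten-membered ring C1–C10 in which C4–C7 are the carbons of a 2,5-bridged furan; C2=C3 with C1 cis to C4; 3-CO2Me; 8-OH), via furylboronate 13 (not isolated)
Conditions: [Ir(OMe)(cod)]2 (2.5 mol %), 4,4'-di-tert-butyl-2,2'-bipyridine, B2pin2, THF, 50 °C; then Pd(OAc)2 (10 mol %), SPhos, K3PO4, THF/H2O 10:1, 40 °C, 2 mM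
Reagents that add atoms: none
Why: Iridium-catalysed C–H borylation selects the only heteroaryl α-C–H (furan C4), and the telescoped intramolecular Suzuki–Miyaura coupling with the electron-poor vinyl bromide closes the [6](2,5)furanophane with retention of alkene geometry, the cis arms on ring A and the Z-bromoacrylate bringing the two ends together.

Step 7
Reactants: 14 furanophane alcohol
Product: 16 pyranone lactol (1S,4S,8S,10R,14R; oxygen bridge C4–O–C8; 4-OH; C5=C6; C7 ketone), via Z-enedione 15 (not isolated)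
Conditions: VO(acac)2 (5 mol %), t-BuOOH, CH2Cl2, 0 °C
Reagents that add atoms: tert-butyl hydroperoxide, CC(C)(C)OO
Why: Achmatowicz oxidative ring expansion (furan → 6-hydroxy-2H-pyran-3(6H)-one): hydroxyl-directed vanadium-catalysed oxidation opens the furan to the Z-enedione, whose C8 hydroxyl closes onto the C4 ketone; the directing effect spares C11=C12 and C2=C3, C8 is untouched, and the new C4 centre is fixed because the one-oxygen bridge can only span the ring cis.

Step 8
Reactants: 16 pyranone lactol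
Product: 17 methyl carbinol (1S,4S,7S,8S,10R,14R; pyranose form with 7-OH and 7-CH3)
Conditions: MeLi (3 equiv), CeCl3 (3 equiv), THF, −78 °C; NH4Cl aq
Reagents that add atoms: methyllithium, [Li]C
Why: Organocerium (Imamoto) 1,2-addition: MeCeCl2 is non-basic and ketone-selective, so it adds to the C7 enone carbonyl and not to the hindered conjugated ester while the lactol sits as its alkoxide, and it attacks the convex face of the bridged pyranone, opposite the C8–C9 bond and the five-carbon bridge, which sets C7 as S.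

Step 9
Reactants: 17 methyl carbinol
Product: 19 furanose diol (1S,4R,7S,8S,10R,14R; oxygen bridge C4–O–C7; 4-OH; 8-OH), via open hydroxy enone 18 (not isolated)
Conditions: PPTS (10 mol %), water-saturated CH2Cl2, 25 °C
Reagents that add atoms: none
Why: Acid-catalysed lactol ring–chain tautomerism (pyranose → furanose ring contraction): the C4 hemiketal opens to the cis-hydroxy enone and recloses through the tertiary C7 hydroxyl to the less strained 4,7-oxa-bridged 2,5-dihydrofuran of the natural product, releasing the C8 hydroxyl and fixing C4 as R by the cis-bridging requirement.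

Step 10
Reactants: 20 1-methyl-1H-imidazole-4-carbaldehyde; 21 malonic acid
Product: 23 (E)-3-(1-methyl-1H-imidazol-4-yl)prop-2-enoic acid (N-methylurocanic acid), via alkylidenemalonic acid 22 (not isolated)
Conditions: pyridine, piperidine (cat.), 100 °C
Reagents that add atoms: none
Why: Knoevenagel–Doebner condensation: the alkylidenemalonic acid decarboxylates in hot pyridine to the thermodynamically favoured (E)-acrylic acid.

Step 11
Reactants: 19 furanose diol; 23 (E)-3-(1-methyl-1H-imidazol-4-yl)prop-2-enoic acid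
Product: 25 sarcodictyin A, via O-acylisourea 24 (not isolated)
Conditions: DCC, DMAP, CH2Cl2, 25 °C
Reagents that add atoms: none
Why: Steglich esterification: the secondary C8 hydroxyl is acylated in preference to the tertiary bridgehead hemiketal hydroxyl at C4, and no stereocentre is touched.

**Compound list**
1 | 2-acetylfuran | CC(=O)c1ccco1 | starting material
2 | (E)-2-methylbut-2-enal | C/C=C(\C)C=O | starting material
3 | (4E)-1-(furan-2-yl)-3-hydroxy-4-methylhex-4-en-1-one (racemic aldol adduct) | C/C=C(\C)C(O)CC(=O)c1ccco1 | intermediate (not isolated)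
4 | (2E,4E)-1-(furan-2-yl)-4-methylhexa-2,4-dien-1-one | C/C=C(C)/C=C/C(=O)c1ccco1 | intermediate
5 | tert-butyl{[(1Z,3E)-1-(furan-2-yl)-4-methylhexa-1,3,5-trien-1-yl]oxy}dimethylsilane | C=C/C(C)=C/C=C(\O[Si](C)(C)C(C)(C)C)c1ccco1 | intermediate
6 | (E)-4-methylpent-2-enal | CC(C)/C=C/C=O | starting material
7 | (1R,2R,6R)-2-[(Z)-2-{[tert-butyl(dimethyl)silyl]oxy}-2-(furan-2-yl)ethenyl]-3-methyl-6-(propan-2-yl)cyclohex-3-ene-1-carbaldehyde | O=C[C@@H]1[C@@H](C(C)C)CC=C(C)[C@@H]1/C=C(\O[Si](C)(C)C(C)(C)C)c1ccco1 | intermediate (not isolated)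
8 | (1R,2R,6R)-2-[2-(furan-2-yl)-2-oxoethyl]-3-methyl-6-(propan-2-yl)cyclohex-3-ene-1-carbaldehyde | O=C[C@@H]1[C@@H](C(C)C)CC=C(C)[C@@H]1CC(=O)c1ccco1 | intermediate
9 | methyl tribromoacetate | COC(=O)C(Br)(Br)Br | starting material
10 | methyl 2,2-dibromo-3-hydroxy-3-[(1R,2R,6R)-2-[2-(furan-2-yl)-2-oxoethyl]-3-methyl-6-(propan-2-yl)cyclohex-3-en-1-yl]propanoate (as chromium alkoxide, either carbinol epimer) | COC(=O)C(Br)(Br)C(O)[C@@H]1[C@@H](C(C)C)CC=C(C)[C@@H]1CC(=O)c1ccco1 | intermediate (not isolated)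
11 | methyl (2Z)-2-bromo-3-[(1R,2R,6R)-2-[2-(furan-2-yl)-2-oxoethyl]-3-methyl-6-(propan-2-yl)cyclohex-3-en-1-yl]prop-2-enoate | COC(=O)/C(Br)=C/[C@@H]1[C@@H](C(C)C)CC=C(C)[C@@H]1CC(=O)c1ccco1 | intermediate
12 | methyl (2Z)-2-bromo-3-[(1R,2R,6R)-2-[(2S)-2-(furan-2-yl)-2-hydroxyethyl]-3-methyl-6-(propan-2-yl)cyclohex-3-en-1-yl]prop-2-enoate | COC(=O)/C(Br)=C/[C@@H]1[C@@H](C(C)C)CC=C(C)[C@@H]1C[C@H](O)c1ccco1 | intermediate
13 | methyl (2Z)-2-bromo-3-[(1R,2R,6R)-2-{(2S)-2-hydroxy-2-[5-(4,4,5,5-tetramethyl-1,3,2-dioxaborolan-2-yl)furan-2-yl]ethyl}-3-methyl-6-(propan-2-yl)cyclohex-3-en-1-yl]prop-2-enoate | COC(=O)/C(Br)=C/[C@@H]1[C@@H](C(C)C)CC=C(C)[C@@H]1C[C@H](O)c1ccc(B2OC(C)(C)C(C)(C)O2)o1 | intermediate (not isolated)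
14 | furanophane alcohol (1S,8S,10R,14R; C4–C7 = furan-2,5-diyl; C2=C3, 3-CO2Me; 8-OH) | COC(=O)/C1=C/[C@@H]2[C@@H](C(C)C)CC=C(C)[C@@H]2C[C@H](O)c2ccc1o2 | intermediate
15 | Z-enedione (1S,8S,10R,14R; C4 and C7 ketones; Z-C5=C6; 8-OH) | COC(=O)/C1=C/[C@@H]2[C@@H](C(C)C)CC=C(C)[C@@H]2C[C@H](O)C(=O)/C=C\C1=O | intermediate (not isolated)
16 | pyranone lactol (1S,4S,8S,10R,14R; C4–O–C8 bridge; 4-OH; C7 ketone) | COC(=O)/C1=C/[C@@H]2[C@@H](C(C)C)CC=C(C)[C@@H]2C[C@@H]3O[C@@]1(O)C=CC3=O | intermediate
17 | methyl carbinol, pyranose form (1S,4S,7S,8S,10R,14R; 7-OH, 7-CH3) | COC(=O)/C1=C/[C@@H]2[C@@H](C(C)C)CC=C(C)[C@@H]2C[C@@H]3O[C@@]1(O)C=C[C@]3(C)O | intermediate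
18 | open hydroxy enone (1S,7S,8S,10R,14R; C4 ketone; Z-C5=C6; 7-OH, 8-OH) | COC(=O)/C1=C/[C@@H]2[C@@H](C(C)C)CC=C(C)[C@@H]2C[C@H](O)[C@@](C)(O)/C=C\C1=O | intermediate (not isolated)
19 | furanose diol (1S,4R,7S,8S,10R,14R; C4–O–C7 bridge; 4-OH, 8-OH) | COC(=O)/C1=C/[C@@H]2[C@@H](C(C)C)CC=C(C)[C@@H]2C[C@H](O)[C@]2(C)C=C[C@@]1(O)O2 | intermediate
20 | 1-methyl-1H-imidazole-4-carbaldehyde | Cn1cnc(C=O)c1 | starting material
21 | malonic acid | OC(=O)CC(=O)O | starting material
22 | 2-[(1-methyl-1H-imidazol-4-yl)methylidene]propanedioic acid | Cn1cnc(C=C(C(=O)O)C(=O)O)c1 | intermediate (not isolated)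
23 | (E)-3-(1-methyl-1H-imidazol-4-yl)prop-2-enoic acid | Cn1cnc(/C=C/C(=O)O)c1 | intermediate
24 | O-acylisourea of 23 with DCC | Cn1cnc(/C=C/C(=O)OC(=NC2CCCCC2)NC2CCCCC2)c1 | intermediate (not isolated)
25 | sarcodictyin A | COC(=O)/C1=C/[C@@H]2[C@@H](C(C)C)CC=C(C)[C@@H]2C[C@H](OC(=O)/C=C/c2cn(C)cn2)[C@]2(C)C=C[C@@]1(O)O2 | target

**Step count:** 11 steps in total; longest linear sequence 10 (steps 1–9 and 11).

**Three steps most likely to fail**

Step 3 (the proposed new step). The triene may hydrolyse before it reacts, may attack through its enol ether carbon to give an open-chain Michael product, or may add with poor endo selectivity. The fallback uses known auxiliary-controlled chemistry and sets out from 6 and 5. Pinnick oxidation of 6 (NaClO2, NaH2PO4, 2-methylbut-2-ene) gives (E)-4-methylpent-2-enoic acid F1. Its pivalic mixed anhydride is coupled with lithiated (S)-4-benzyloxazolidin-2-one to give (4S)-4-benzyl-3-[(E)-4-methylpent-2-enoyl]oxazolidin-2-one F2. An Et2AlCl-promoted Diels–Alder reaction of F2 with triene 5 (CH2Cl2, −78 → −30 °C; chelated s-cis imide, diene adds endo and anti to the benzyl group) gives the imide cycloadduct F3. LiBH4 removes the auxiliary to give the primary alcohol F4, and Dess–Martin oxidation returns to the route at 7, which is hydrolysed to 8 as in step 3.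

Step 6. The electron-rich furylboronate may protodeboronate, the strained ten-membered ring may close slowly, and the vinylpalladium intermediate may instead insert into the C11=C12 alkene. The fallback changes both the bond-forming mode and the order, and sets out from 11. The 2-acylfuran, the best substrate class for concerted metalation–deprotonation, is cyclised directly by palladium-catalysed C–H alkenylation (Pd(OAc)2, KOAc, DMA, 110 °C, 1 mM; the weak carboxylate base is chosen so that ketone α-vinylation is not promoted) to give the furanophane ketone F5. The transfer hydrogenation of step 5 is then run on the macrocycle, and the route is rejoined at 14.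

Step 8. The lactol alkoxide may open to the enedione and take up a second methyl at C4, or the ester may be attacked. The fallback masks the lactol first and sets out from 16. PPTS in methanol gives the pyranone methyl ketal F6, in which only the C7 ketone is electrophilic. MeLi/CeCl3 then gives the methyl carbinol methyl ketal F7. PPTS in wet acetonitrile hydrolyses the ketal and triggers the ring contraction in the same operation, so the route is rejoined at 19.

**Further compounds**
F1 | step 3 | (E)-4-methylpent-2-enoic acid | CC(C)/C=C/C(=O)O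
F2 | step 3 | (4S)-4-benzyl-3-[(E)-4-methylpent-2-enoyl]oxazolidin-2-one | CC(C)/C=C/C(=O)N1[C@@H](Cc2ccccc2)COC1=O
F3 | step 3 | (4S)-4-benzyl-3-{[(1R,2R,6R)-2-[(Z)-2-{[tert-butyl(dimethyl)silyl]oxy}-2-(furan-2-yl)ethenyl]-3-methyl-6-(propan-2-yl)cyclohex-3-en-1-yl]carbonyl}oxazolidin-2-one | O=C([C@@H]1[C@@H](C(C)C)CC=C(C)[C@@H]1/C=C(\O[Si](C)(C)C(C)(C)C)c1ccco1)N1[C@@H](Cc2ccccc2)COC1=O
F4 | step 3 | [(1R,2S,6R)-2-[(Z)-2-{[tert-butyl(dimethyl)silyl]oxy}-2-(furan-2-yl)ethenyl]-3-methyl-6-(propan-2-yl)cyclohex-3-en-1-yl]methanol | OC[C@@H]1[C@@H](C(C)C)CC=C(C)[C@@H]1/C=C(\O[Si](C)(C)C(C)(C)C)c1ccco1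
F5 | step 6 | furanophane ketone (1S,10R,14R; C4–C7 = furan-2,5-diyl; C2=C3, 3-CO2Me; C8 ketone) | COC(=O)/C1=C/[C@@H]2[C@@H](C(C)C)CC=C(C)[C@@H]2CC(=O)c2ccc1o2
F6 | step 8 | pyranone methyl ketal (1S,4S,8S,10R,14R; C4–O–C8 bridge; 4-OCH3; C7 ketone) | COC(=O)/C1=C/[C@@H]2[C@@H](C(C)C)CC=C(C)[C@@H]2C[C@@H]3O[C@@]1(OC)C=CC3=O
F7 | step 8 | methyl carbinol methyl ketal (1S,4S,7S,8S,10R,14R; 4-OCH3; 7-OH, 7-CH3) | COC(=O)/C1=C/[C@@H]2[C@@H](C(C)C)CC=C(C)[C@@H]2C[C@@H]3O[C@@]1(OC)C=C[C@]3(C)O
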